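The dearomatised ring is cut at C2–C3 and C5–C6: the quaternary stereocentre C4 (methyl, prenyl) with its flanking carbonyl carbons C3 and C5 is a desymmetrised methyl(prenyl)malonate, and C6–C1–C2 with the acetyl group is acetylacetone. The key step is a Claisen ring closure of the open-chain methyl 3,5,7-trioxooctanoate that carries this quaternary carbon next to its ester: the doubly activated C2 carbanion attacks ester carbon C3 and closes the six-membered acyl-trione ring in one operation, with C4 already configured and C6–H left free. C6 then adds to an ortho-quinone methide made from the Mannich base of 3-prenylphloroacetophenone, which installs the CH2 bridge to the intact aromatic ring.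

Key step: step 5

Remarks on the chemistry (one line each):
- Ring numbering of the dearomatised ring: C1 is the carbonyl carbon between C2 (acetyl-bearing) and C6 (bridge-bearing); C3, C4 (quaternary) and C5 follow from C2.
- Enolised polycarbonyl compounds are drawn as one tautomer, and CIP descriptors refer to the tautomer drawn.
- Assumption: the esterase in step 2 is taken to cleave the ester group that leaves (R)-4; sense and level of selectivity are to be verified by chiral HPLC and correlation with resolved material before 4 is carried on.
- For the resolution fallback, the amine is defined as the enantiomer that pairs with the (R)-acid in the less soluble 1-phenylethylammonium salt.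
- Enolate, phenolate and ammonium forms that arise by simple proton transfer are counted as the parent compound; the preformed acetylacetone dianion and the quinone methide receive their own numbers.

Step 1
Reactants: 1 dimethyl methylmalonate; 2 prenyl bromide (1-bromo-3-methylbut-2-ene)
Product: 3 dimethyl 2-methyl-2-(3-methylbut-2-en-1-yl)malonate
Conditions: NaH (1.1 equiv), THF, 0 °C; then 2 (1.05 equiv), 0 °C → rt
Reagents that add atoms: none
Why: Malonic ester alkylation, in which the soft sodium enolate displaces bromide at the unsubstituted allylic terminus (SN2, linear prenyl isomer) and the product, having no alpha hydrogen, cannot be alkylated again.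

Step 2
Reactants: 3 dimethyl 2-methyl-2-(3-methylbut-2-en-1-yl)malonate
Product: 4 (R)-3-methoxy-2-methyl-2-(3-methylbut-2-en-1-yl)-3-oxopropanoic acid
Conditions: pig liver esterase, 0.1 M sodium phosphate buffer (NaH2PO4/Na2HPO4) pH 7.5, 10% DMSO, 25 °C, stopped at one equivalent of acid; cold citric acid to pH 3, EtOAc extraction
Reagents that add atoms: water, O
Why: Enzymatic desymmetrisation (enantiotopic-group-selective ester hydrolysis) of a prochiral 2,2-disubstituted dimethyl malonate, a standard substrate class for this esterase, in which the chiral active site distinguishes the two ester groups and thereby creates the quaternary stereocentre, while hydrolysis stops at the monoacid because the carboxylate is not a substrate.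

Step 3
Reactants: 4 (R)-3-methoxy-2-methyl-2-(3-methylbut-2-en-1-yl)-3-oxopropanoic acid
Product: 5 methyl (S)-2-(chlorocarbonyl)-2,5-dimethylhex-4-enoate
Conditions: 1-chloro-N,N,2-trimethylprop-1-en-1-amine (1.2 equiv), CH2Cl2, 0 °C → rt; volatiles and amide stripped at 0.1 mbar, crude used at once
Reagents that add atoms: 1-chloro-N,N,2-trimethylprop-1-en-1-amine, CC(C)=C(Cl)N(C)C
Why: Acid chloride formation through an alpha-chloroenamine (an acyloxyiminium chloride collapses to the acyl chloride and an amide) releases no HCl, so the trisubstituted alkene is neither hydrochlorinated nor lactonised onto, and the quaternary alpha carbon excludes ketene formation and epimerisation (the change of descriptor from R to S is only a change in CIP priority).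

Step 4
Reactants: 5 methyl (S)-2-(chlorocarbonyl)-2,5-dimethylhex-4-enoate; 6 acetylacetone
Product: 8 methyl (R)-2-methyl-2-(3-methylbut-2-en-1-yl)-3,5,7-trioxooctanoate, via acetylacetone sodium lithium dianion 7 (not isolated)
Conditions: 6 (2.5 equiv), NaH (2.5 equiv) then n-BuLi (2.5 equiv), THF, 0 °C; 5 (1.0 equiv) added slowly at −78 °C; cold 1 M HCl to pH 4; excess 6 removed under vacuum
Reagents that add atoms: none
Why: Acylation of a beta-diketone 1,3-dianion at its terminal, most nucleophilic carbon by an acid chloride, where the amine-free excess dianion deprotonates the new acidic methylene and so protects the product from a second acylation, and the acid chloride reacts far faster at −78 °C than the neopentyl-type methyl ester.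

Step 5
Reactants: 8 methyl (R)-2-methyl-2-(3-methylbut-2-en-1-yl)-3,5,7-trioxooctanoate
Product: 9 (R)-2-acetyl-3,5-dihydroxy-4-methyl-4-(3-methylbut-2-en-1-yl)cyclohexa-2,5-dien-1-one
Conditions: KOtBu (2.5 equiv), THF, 0 °C → 40 °C; cold 1 M HCl quench
Reagents that add atoms: none
Why: Two equivalents of base convert 8 into its bis-enolate (C6 and C2 deprotonated), in which all three ketones are enolate-masked and the methyl ester on the quaternary carbon is the only free electrophile, so the doubly stabilised C2 carbanion adds to ester carbon C3 and expels methoxide, forming the C2–C3 bond. The closest known reaction type is the Claisen (Dieckmann-type) cyclisation of 3,5,7-triketo esters to acylphloroglucinol-type rings, together with Dieckmann closures onto esters bearing an alpha-quaternary carbon. The six-membered carbocycle (C2, C3, C4, C5, C6, C1) closes by a 6-exo-trig acyl substitution, allowed for the delocalised C2 enolate in either its enolendo (C1=C2) or enolexo form. No stereocentre is created: C4 was set in step 2, has no hydrogen and is not a reacting atom, and its absolute sense in the ring follows from the acid-derived carbon becoming C5 (next to C6–H) and the ester carbon becoming C3 (next to acetyl-bearing C2). The step needs C- over O-acylation, Claisen over aldol closure and no retro-Claisen cleavage at C4–C5; these are secured because C2 is the only carbon nucleophile that reaches the ester through a six-membered transition state, the alternative aldol would require the acetyl methyl carbanion to attack the enolate-masked neopentyl C5, an enol lactone formed through oxygen remains an activated acyl donor that can return to the open chain, and the hindered alkoxide does not add to carbonyl groups. Deprotonation of the strongly acidic product to its dianion makes the closure irreversible.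

Step 6
Reactants: 10 2,4,6-trihydroxyacetophenone; 2 prenyl bromide
Product: 11 1-[2,4,6-trihydroxy-3-(3-methylbut-2-en-1-yl)phenyl]ethan-1-one (3-prenyl-2,4,6-trihydroxyacetophenone)
Conditions: 2 (0.9 equiv), 10% aq KOH, 0 °C; acidify, chromatography
Reagents that add atoms: none
Why: C-alkylation of the ambident phloroglucinolate in water, where hydrogen bonding to oxygen steers the soft allylic bromide to ring carbon, a deficit of bromide at 0 °C limits di-prenylation, and the mono-C-prenyl product is separable from recovered 10 and over-alkylated material.

Step 7
Reactants: 11 3-prenyl-2,4,6-trihydroxyacetophenone; 12 dimethylmethyleneiminium iodide (Eschenmoser salt)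
Product: 13 1-{3-[(dimethylamino)methyl]-2,4,6-trihydroxy-5-(3-methylbut-2-en-1-yl)phenyl}ethan-1-one
Conditions: 12 (1.1 equiv), CH2Cl2/MeCN, 0 °C → rt; sat. aq NaHCO3; used without chromatography
Reagents that add atoms: none
Why: Mannich aminomethylation (electrophilic aromatic substitution by the preformed iminium ion) at the only unsubstituted carbon of the highly activated ring needs neither added acid nor heat, and the HI formed is held by the product amine, so the prenyl group is not cyclised.

Step 8
Reactants: 9 (R)-2-acetyl-3,5-dihydroxy-4-methyl-4-(3-methylbut-2-en-1-yl)cyclohexa-2,5-dien-1-one; 13 Mannich base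
Product: 15 target CNP0192978.1 (R)-2-acetyl-6-{[3-acetyl-2,4,6-trihydroxy-5-(3-methylbut-2-en-1-yl)phenyl]methyl}-3,5-dihydroxy-4-methyl-4-(3-methylbut-2-en-1-yl)cyclohexa-2,5-dien-1-one, via ortho-quinone methide 14 (not isolated)
Conditions: 9 (1.0 equiv), 13 (1.1 equiv), Et3N (1.1 equiv), 1,4-dioxane, 70 °C, Ar; cold 1 M HCl wash
Reagents that add atoms: none
Why: Loss of dimethylamine from the phenolate/ammonium form of 13 gives ortho-quinone methide 14, which cannot be trapped by its own fully substituted ring and is taken by the enolate of 9 at C6, its only carbon nucleophile bearing a hydrogen, in a Michael addition driven by rearomatisation (the Mannich-base route to methylene-bridged acylphloroglucinol dimers), with C4 remote and unaffected.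

Compound list
1 | dimethyl methylmalonate | COC(=O)C(C)C(=O)OC | starting material
2 | prenyl bromide (1-bromo-3-methylbut-2-ene) | CC(C)=CCBr | starting material
3 | dimethyl 2-methyl-2-(3-methylbut-2-en-1-yl)malonate (prochiral) | COC(=O)C(C)(CC=C(C)C)C(=O)OC | intermediate
4 | (R)-3-methoxy-2-methyl-2-(3-methylbut-2-en-1-yl)-3-oxopropanoic acid | COC(=O)[C@](C)(CC=C(C)C)C(=O)O | intermediate
5 | methyl (S)-2-(chlorocarbonyl)-2,5-dimethylhex-4-enoate | COC(=O)[C@](C)(CC=C(C)C)C(=O)Cl | intermediate
6 | acetylacetone (pentane-2,4-dione) | CC(=O)CC(C)=O | starting material
7 | acetylacetone sodium lithium 1,3-dianion (not isolated) | [Na+].[Li+].[CH2-]C(=O)[CH-]C(C)=O | intermediate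
8 | methyl (R)-2-methyl-2-(3-methylbut-2-en-1-yl)-3,5,7-trioxooctanoate | COC(=O)[C@](C)(CC=C(C)C)C(=O)CC(=O)CC(C)=O | intermediate
9 | (R)-2-acetyl-3,5-dihydroxy-4-methyl-4-(3-methylbut-2-en-1-yl)cyclohexa-2,5-dien-1-one | CC(=O)C1=C(O)[C@](C)(CC=C(C)C)C(O)=CC1=O | intermediate
10 | 2,4,6-trihydroxyacetophenone | CC(=O)c1c(O)cc(O)cc1O | starting material
11 | 1-[2,4,6-trihydroxy-3-(3-methylbut-2-en-1-yl)phenyl]ethan-1-one | CC(=O)c1c(O)cc(O)c(CC=C(C)C)c1O | intermediate
12 | dimethylmethyleneiminium iodide (Eschenmoser salt) | C=[N+](C)C.[I-] | starting material
13 | 1-{3-[(dimethylamino)methyl]-2,4,6-trihydroxy-5-(3-methylbut-2-en-1-yl)phenyl}ethan-1-one | CC(=O)c1c(O)c(CN(C)C)c(O)c(CC=C(C)C)c1O | intermediate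
14 | ortho-quinone methide, 2-acetyl-3,5-dihydroxy-6-methylidene-4-(3-methylbut-2-en-1-yl)cyclohexa-2,4-dien-1-one numbered from the ring ketone (not isolated) | CC(=O)C1=C(O)C(=C)C(=O)C(CC=C(C)C)=C1O | intermediate
15 | (R)-2-acetyl-6-{[3-acetyl-2,4,6-trihydroxy-5-(3-methylbut-2-en-1-yl)phenyl]methyl}-3,5-dihydroxy-4-methyl-4-(3-methylbut-2-en-1-yl)cyclohexa-2,5-dien-1-one (CNP0192978.1) | CC(=O)C1=C(O)[C@](C)(CC=C(C)C)C(O)=C(Cc2c(O)c(CC=C(C)C)c(O)c(C(C)=O)c2O)C1=O | target

Total step count: 8. Longest linear sequence: 6 steps (steps 1, 2, 3, 4, 5, 8); the aromatic branch (steps 6 and 7) joins at step 8.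

Steps most likely to fail

Step 2. The esterase may discriminate poorly between the two ester groups of a substrate whose larger substituent is a branched five-carbon allyl group, or may prefer the other ester, so that the half-ester arrives with low or opposite enantiomeric excess. The fallback replaces enzymatic desymmetrisation by classical resolution and sets out from 3. Monosaponification with KOH (1.0 equiv) in MeOH/H2O at rt should give racemic 3-methoxy-2-methyl-2-(3-methylbut-2-en-1-yl)-3-oxopropanoic acid F1. Treatment with 1-phenylethylamine, whichever enantiomer crystallises with the (R)-acid, in EtOAc/hexane should precipitate 1-phenylethylammonium (R)-3-methoxy-2-methyl-2-(3-methylbut-2-en-1-yl)-3-oxopropanoate F2, recrystallised to constant rotation, while the diastereomeric 1-phenylethylammonium (S)-3-methoxy-2-methyl-2-(3-methylbut-2-en-1-yl)-3-oxopropanoate F3 stays in the mother liquor. Cold aqueous citric acid releases the acid from F2, and the route is rejoined at 4. The same crystallisation upgrades partly enriched material from the enzymatic step.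

Step 5. Ring closure at the neopentyl-type ester may be outrun by O-acylation to an enol lactone, by retro-Claisen fragmentation at C4–C5, or by simple failure of the hindered ester to react. The fallback replaces the de novo ring construction by alkylative dearomatisation and resolution and sets out from 11. MeI (1.0 equiv) with NaOMe in MeOH at 0 °C → rt should methylate the prenyl-bearing ring carbon of the phloroglucinolate and give racemic 2-acetyl-3,5-dihydroxy-4-methyl-4-(3-methylbut-2-en-1-yl)cyclohexa-2,5-dien-1-one F4. F4 is freed from aromatic material methylated at the free ring carbon by extraction of the far more acidic trione into aqueous NaHCO3. Preparative chromatography on a polysaccharide chiral phase with an acidic modifier then removes (S)-2-acetyl-3,5-dihydroxy-4-methyl-4-(3-methylbut-2-en-1-yl)cyclohexa-2,5-dien-1-one F5, and the (R)-enantiomer rejoins the route at 9. Its configuration is to be assigned by electronic circular dichroism against calculation.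

Step 8. The quinone methide may be lost to self-condensation, or the methylene bridge may migrate between rings under the warm, mildly basic conditions (retro-Mannich and retro-Michael scrambling), which would lead to symmetrical bis-adducts. The fallback reverses the roles of the two halves and sets out from 9. Dimethylmethyleneiminium iodide 12 in CH2Cl2 at 0 °C should aminomethylate C6 to give (R)-2-acetyl-6-[(dimethylamino)methyl]-3,5-dihydroxy-4-methyl-4-(3-methylbut-2-en-1-yl)cyclohexa-2,5-dien-1-one F6. Warming F6 with 11 in dioxane should release dimethylamine and the transient 2-acetyl-3-hydroxy-4-methyl-6-methylidene-4-(3-methylbut-2-en-1-yl)cyclohex-2-ene-1,5-dione F7 (C4 unchanged). F7 is attacked by the only free aromatic carbon of 11 in a Friedel–Crafts-type conjugate addition and tautomerises, rejoining the route at 15.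

Further compounds
F1 | step 2 | racemic 3-methoxy-2-methyl-2-(3-methylbut-2-en-1-yl)-3-oxopropanoic acid | COC(=O)C(C)(CC=C(C)C)C(=O)O
F2 | step 2 | 1-phenylethylammonium (R)-3-methoxy-2-methyl-2-(3-methylbut-2-en-1-yl)-3-oxopropanoate (configuration of the amine, the same in F2 and F3, not encoded in the SMILES) | COC(=O)[C@](C)(CC=C(C)C)C(=O)[O-].CC([NH3+])c1ccccc1
F3 | step 2 | 1-phenylethylammonium (S)-3-methoxy-2-methyl-2-(3-methylbut-2-en-1-yl)-3-oxopropanoate | COC(=O)[C@@](C)(CC=C(C)C)C(=O)[O-].CC([NH3+])c1ccccc1
F4 | step 5 | racemic 2-acetyl-3,5-dihydroxy-4-methyl-4-(3-methylbut-2-en-1-yl)cyclohexa-2,5-dien-1-one | CC(=O)C1=C(O)C(C)(CC=C(C)C)C(O)=CC1=O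
F5 | step 5 | (S)-2-acetyl-3,5-dihydroxy-4-methyl-4-(3-methylbut-2-en-1-yl)cyclohexa-2,5-dien-1-one | CC(=O)C1=C(O)[C@@](C)(CC=C(C)C)C(O)=CC1=O
F6 | step 8 | (R)-2-acetyl-6-[(dimethylamino)methyl]-3,5-dihydroxy-4-methyl-4-(3-methylbut-2-en-1-yl)cyclohexa-2,5-dien-1-one | CC(=O)C1=C(O)[C@](C)(CC=C(C)C)C(O)=C(CN(C)C)C1=O
F7 | step 8 | 2-acetyl-3-hydroxy-4-methyl-6-methylidene-4-(3-methylbut-2-en-1-yl)cyclohex-2-ene-1,5-dione | CC(=O)C1=C(O)[C@](C)(CC=C(C)C)C(=O)C(=C)C1=O
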